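## The problem

The target (20, CNP0296800.3) is a 2,3-dihydrobenzofuran. Its dihydrofuran ring (O1, C2, C3) is fused through C3a and C7a to a benzo ring carrying a free hydroxyl at C4 and an (E)-4-hydroxy-3-methoxystyryl arm at C6; C2 bears a 4-hydroxy-3-methoxyphenyl (guaiacyl) ring and C3 a 3,5-dihydroxyphenyl (resorcinol) ring. The only stereocentres are C2 and C3, both R and trans. The trans relation is the more stable one and can be relayed from C3 to C2, because C3 cannot ionise whereas the C2–O1 bond can open and re-close; the absolute sense must come from outside the skeleton. The groups that will not survive rough treatment are these: the four free phenols and the electron-rich stilbene (oxidants, light, strong acid; the alkene also rules out hydrogenolysis), the C2–O1 bond (a benzylic ether para to an oxygenated ring, which ionises under acid), and the C2–C3 bond, which is one dehydrogenation away from a 2,3-diarylbenzofuran in which both stereocentres are lost. Two aryl methyl ethers must reach the end, so the phenols need a protecting group that is distinguishable from methyl and removable without hydrogen. The enabling feature is that C3a lies between the two oxygen-bearing carbons C4 and C7a: the benzo ring is the aromatised form of a cyclohexane-1,3-dione whose central carbon is C3a, whose oxygens become O1 and the C4 hydroxyl, and whose C5 (C6 of the target) lies on the mirror plane and can carry the styryl arm. The carbon and oxygen nucleophiles needed to build the dihydrofuran ring are therefore the two ends of one symmetric 1,3-dinucleophile, no regiochemical question arises at C3a, and the benzo ring can be aromatised after the heterocycle is in place.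

## Retrosynthesis

**20 from 19.** The four benzyl–oxygen bonds are cut. Benzyl is chosen because it survives alkoxide, amide base, carbonate and hot aqueous acid, is distinct from the two methyl ethers, and can be cleaved by a Lewis acid with a cation scavenger, so the stilbene never sees hydrogen. The C4 hydroxyl needs no protection because it is only created one step earlier. The forward reaction must cleave four aryl benzyl ethers without touching the methyl ethers, the alkene or the C2–O1 bond.

**19 from 16.** Two hydrogens are added back across C5–C6, turning the phenol into the vinylogous ester 16, a tetrahydrobenzofuran-4-one. The neighbouring option, keeping the arene and forging C3a–C3 on a 5-styrylresorcinol, would have to direct a bulky electrophile to the hindered position between the two oxygens rather than to the positions para to them. The dione oxidation level has a single nucleophilic carbon and removes that question. The forward dehydrogenation must be confined to C5–C6 and must never reach C2–C3, which argues for a site-specific α′-functionalisation and elimination rather than a quinone or a hot metal surface.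

**16 from 11, 12 and 6.** Three bonds are cut at once: C3a–C3, C3–C2 and C2–O1. The dione 11 supplies C3a and O1, the aldehyde carbon of 12 becomes C3, and the ylide carbon of 6 becomes C2. Cuts that sever only C2–O1 or O1–C7a leave an acyclic, stereodefined diaryl precursor still to be made; this cut makes the ring and both stereocentres from an achiral dione, a commercial achiral aldehyde and a sulfonium salt whose chiral sulfide is released for recovery. The forward reaction must (a) deliver the ylide to the arylidene dione and not to free aldehyde, (b) close through oxygen, trans, and (c) take its absolute sense from the sulfide. It is run in one flask but staged: condensation first, ylide second.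

**11 from 9, 8 and 7.** The dione ring is opened by a retro-Claisen and retro-Michael sequence to the dienone 9 and a malonate unit; 9 goes back by two stabilised-ylide Wittig homologations through enal 8 to commercial O-benzylvanillin 7. The spectator on the dione is deliberately the finished (E)-styryl arm rather than an ester. It is not conjugated to the dione, is inert to the ylide, and removes all reduction, oxidation and olefination steps after the key step. The price is that step 9 must use reagents that spare an alkene.

**6 from 3 and 5; 5 from 4; 3 from 2 and 1.** The sulfonium salt is cut at the benzylic C–S bond into the twofold-symmetric thiolane 3 and bromide 5, the latter from commercial alcohol 4. The thiolane is cut at both C–S bonds to the dimesylate 2 of commercial diol 1. Two SN2 inversions turn the (2S,5S) diol into the (2R,5R) thiolane.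

## Roads not taken

**Alternative 1:** The cut runs through the benzo ring itself (C3a–C7a, C4–C5 and the ring-closing bond). In the forward direction 3-styrylcyclobutenone A2 is heated with the triisopropylsilyl ynol ether A3, which already carries both stereocentres as a 1,2-diaryl unit with the C2 oxygen silylated. A Danheiser benzannulation (four-electron ring opening, ketene–alkyne (2+2) addition, second ring opening, six-electron closure, tautomerisation) would give the resorcinol monosilyl ether A1; unmasking the benzylic carbinol and closing O1–C2 would follow.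
- Merits: the benzo ring arrives aromatic with all substituents placed and the two oxygens differentiated, the styryl arm comes in with A2, and no dehydrogenation is ever needed next to the stereocentres.
- Weak points: A3 is a long synthesis in its own right (an enantioselective 1,2-diaryl stereodiad, then ester-to-ynolate homologation and silylation). The benzannulation must place a bulky secondary diarylethyl group between two oxygens at elevated temperature. The final closure at the carbinol must proceed with net retention, that is, through a benzylic cation under ionising conditions.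
- Comparison: this road is better in that it never risks oxidising the dihydrofuran and takes its stereocentres from established acyclic asymmetric chemistry. The chosen plan sets against it one step that forms three bonds, the ring and both stereocentres from simple parts, and a much shorter sequence overall.

**Alternative 2:** The cut is O1–C7a and C3–C3a. Fluoride would release an aryne from silyl triflate A5; the alkoxide of mandelate A6 adds at the aryne carbon remote from the benzyloxy group, and the resulting aryl anion is acylated by the ester, giving benzofuranone A4.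
- Merits: the core is reached in very few steps, the alkoxy group directs the aryne addition, the benzo ring is aromatic from the outset, and the bromide is a handle for a late Heck reaction, which makes the road modular.
- Weak points: A4 is racemic and its C2 is an enolisable α-aryl-α-alkoxy ketone carbon. The C3 aryl group is still missing and must be added to a ketone flanked by the peri benzyloxy group, followed by removal of the tertiary hydroxyl. Absolute configuration has no source other than a resolution or a difficult asymmetric reduction of a tetrasubstituted benzofuran, which would give cis first. A5 itself takes several steps.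
- Comparison: in modularity and in avoiding any aromatisation this road is at least as good. The chosen plan sets against it that both stereocentres, relative and absolute, are settled in the ring-forming step.

**Alternative 3:** Only O1–C2 is cut. Ag2O would oxidise the 4-hydroxybenzyl unit of triarylethane A8 to its quinone methide stage, and either of the two equivalent ortho hydroxyls would add to close the ring trans to the C3 aryl group, giving the tri-O-benzyl ether A7.
- Merits: C2 is set by C3 through substrate control, the symmetric resorcinol leaves no regiochemical choice, and A7 is one debenzylation from the target, one step fewer after the key step than in the chosen plan.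
- Weak points: A8 must already hold the C3 stereocentre in enantiopure form, a triarylmethine flanked by a 2,6-dihydroxyaryl ring, which is hard to make asymmetrically and lengthens the linear sequence. The benzylic CH2 to be oxidised is not activated by extended conjugation, while a free resorcinol and an electron-rich stilbene compete for the oxidant. The product's free 4-hydroxyphenyl group at C2 invites over-oxidation to the benzofuran.
- Comparison: the endgame is shorter and the trans relation more securely substrate-controlled than in the chosen plan. The chosen plan sets against it that no oxidant meets a free phenol before the last intermediate, and that C3 and C2 are created together rather than C3 having to be bought beforehand.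

Key step: step 8

Assumption: the (2R,5R)-thiolane is taken to steer the ylide carbon with the same facial sense as in its benzylidene transfer to aldehydes, which corresponds to R at C2 after the inverting ring closure; were the sense opposite, the enantiomer of 1 would be used and nothing else would change.

## Route

Step 1
Reactants: 1 (2S,5S)-hexane-2,5-diol
Product: 2 (2S,5S)-hexane-2,5-diyl dimethanesulfonate
Conditions: MsCl, Et3N, CH2Cl2, −20 → 0 °C
Reagents that add atoms: methanesulfonyl chloride, CS(=O)(=O)Cl
Why: O-Sulfonylation of both secondary alcohols; no bond to a stereocentre is broken, so the (2S,5S) configuration is carried over.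

Step 2
Reactants: 2 (2S,5S)-hexane-2,5-diyl dimethanesulfonate
Product: 3 (2R,5R)-2,5-dimethylthiolane
Conditions: Na2S·9H2O, DMSO, 23 °C
Reagents that add atoms: sodium sulfide, [Na+].[Na+].[S-2]
Why: Double SN2 thioetherification, first intermolecular and then 5-exo-tet; each displacement inverts, so the (2S,5S) dimesylate gives the trans (2R,5R) thiolane with a twofold axis.

Step 3
Reactants: 4 [4-(benzyloxy)-3-methoxyphenyl]methanol
Product: 5 1-(benzyloxy)-4-(bromomethyl)-2-methoxybenzene
Conditions: PBr3, Et2O, 0 °C
Reagents that add atoms: phosphorus tribromide, BrP(Br)Br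
Why: Standard conversion of a benzylic alcohol into the bromide through its phosphite ester; the aryl benzyl and methyl ethers are inert at 0 °C.

Step 4
Reactants: 3 (2R,5R)-2,5-dimethylthiolane; 5 1-(benzyloxy)-4-(bromomethyl)-2-methoxybenzene
Product: 6 (2R,5R)-1-[4-(benzyloxy)-3-methoxybenzyl]-2,5-dimethylthiolan-1-ium tetrafluoroborate
Conditions: NaBF4, acetone, 23 °C
Reagents that add atoms: sodium tetrafluoroborate, [Na+].F[B-](F)(F)F
Why: S-Alkylation of a thioether by an activated benzylic bromide with anion metathesis; the non-nucleophilic counter-ion and the precipitation of NaBr suppress the reverse reaction, and because the two sulfur lone pairs are equivalent a single salt forms in which sulfur is not a stereocentre.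

Step 5
Reactants: 7 4-(benzyloxy)-3-methoxybenzaldehyde
Product: 8 (2E)-3-[4-(benzyloxy)-3-methoxyphenyl]prop-2-enal
Conditions: Ph3P=CHCHO (0.95 equiv), toluene, 80 °C
Reagents that add atoms: (triphenylphosphoranylidene)acetaldehyde, O=CC=P(c1ccccc1)(c1ccccc1)c1ccccc1
Why: Wittig olefination with a formyl-stabilised ylide gives the E enal; the ylide is kept slightly deficient to limit a second homologation of the product.

Step 6
Reactants: 8 (2E)-3-[4-(benzyloxy)-3-methoxyphenyl]prop-2-enal
Product: 9 (3E,5E)-6-[4-(benzyloxy)-3-methoxyphenyl]hexa-3,5-dien-2-one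
Conditions: Ph3P=CHC(O)CH3, toluene, 90 °C
Reagents that add atoms: 1-(triphenylphosphoranylidene)propan-2-one, CC(=O)C=P(c1ccccc1)(c1ccccc1)c1ccccc1
Why: Wittig olefination with a keto-stabilised ylide sets the new alkene E and avoids the double condensation that an aldol reaction with acetone could give.

Step 7
Reactants: 9 (3E,5E)-6-[4-(benzyloxy)-3-methoxyphenyl]hexa-3,5-dien-2-one
Product: 11 5-{(E)-2-[4-(benzyloxy)-3-methoxyphenyl]ethenyl}cyclohexane-1,3-dione, via cyclic beta-keto ester 10 (not isolated)
Conditions: CH2(CO2Et)2, NaOEt, EtOH, reflux; aq NaOH, reflux; then HCl, 70 °C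
Reagents that add atoms: diethyl malonate, CCOC(=O)CC(=O)OCC
Why: Classical Michael–Claisen synthesis of a 5-substituted cyclohexane-1,3-dione: malonate adds 1,4 to the enone (the styrene stays conjugated), the methyl ketone enolate closes onto one ester to give 10 as its sodium enolate, and saponification with decarboxylation gives 11; a 1,6-adduct cannot close to a six-membered ring and reverts.

Step 8
Reactants: 11 5-{(E)-2-[4-(benzyloxy)-3-methoxyphenyl]ethenyl}cyclohexane-1,3-dione; 12 3,5-bis(benzyloxy)benzaldehyde; 6 (2R,5R)-1-[4-(benzyloxy)-3-methoxybenzyl]-2,5-dimethylthiolan-1-ium tetrafluoroborate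
Product: 16 (2R,3R)-2-[4-(benzyloxy)-3-methoxyphenyl]-3-[3,5-bis(benzyloxy)phenyl]-6-{(E)-2-[4-(benzyloxy)-3-methoxyphenyl]ethenyl}-3,5,6,7-tetrahydro-1-benzofuran-4(2H)-one (both C6 epimers), via 2-arylidene dione 13 (not isolated), via bis-dione Michael adduct 14 (not isolated), via sulfonium enolate betaine 15 (not isolated)
Conditions: 11 (1.3 equiv), ethylenediammonium diacetate (EDDA, 10 mol %), 4 Å MS, MeCN, 23 °C; then 6, Cs2CO3, 0 → 23 °C
Reagents that add atoms: none
Why: EDDA-catalysed Knoevenagel condensation of 11 with 12 forms C3a–C3 in the arylidene dione 13, which is parked reversibly as its Michael adduct 14 with a second molecule of 11; once Cs2CO3 turns 6 into the benzylide, the ylide carbon adds to the exocyclic carbon of 13 (C3–C2) and the enolate oxygen of betaine 15 displaces the thiolane in a 5-exo-tet SN2 closure (C2–O1) that forms the dihydrofuran ring. The closest known reaction type is the Knoevenagel–Michael–O-alkylation cascade (formal (4+1) annulation) of cyclic 1,3-diones, aldehydes and sulfonium or pyridinium ylides to trans-2,3-dihydrofurans, run here with a stoichiometric chiral sulfide as in asymmetric ylide epoxidation and cyclopropanation. C2 is controlled by the twofold-symmetric thiolane: the ylide aryl group turns away from the flanking methyl group while the other methyl group screens one face, so 13 is met by a single ylide face, and the SN2 closure then inverts that carbon to R. C3 is controlled by the relative topicity of the addition together with the closure: only the betaine with the two aryl groups anti can place enolate oxygen and sulfonium anti-periplanar without an aryl–aryl eclipse, and because addition to so stabilised an enolate is reversible the other betaine reverts rather than closes, which gives the trans (2R,3R) product. The selectivity the step needs is capture of the ylide by 13 and not by free 12 (Corey–Chaykovsky epoxidation); it is secured by finishing the condensation before base is added, by the excess of 11, and by the far higher electrophilicity of an alkylidene 1,3-dione compared with an aryl aldehyde. Closure through oxygen and not carbon is secured by the six-membered dione, whose enolate oxygen reaches the sulfonium carbon through a five-membered transition state, whereas C-attack would give a strained spirocyclopropane. The symmetry of 11 removes any regiochemical choice; its two oxygens differ only in giving the two C6 epimers, which converge in step 9.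

Step 9
Reactants: 16 (2R,3R)-2-[4-(benzyloxy)-3-methoxyphenyl]-3-[3,5-bis(benzyloxy)phenyl]-6-{(E)-2-[4-(benzyloxy)-3-methoxyphenyl]ethenyl}-3,5,6,7-tetrahydro-1-benzofuran-4(2H)-one
Product: 19 (2R,3R)-2-[4-(benzyloxy)-3-methoxyphenyl]-3-[3,5-bis(benzyloxy)phenyl]-6-{(E)-2-[4-(benzyloxy)-3-methoxyphenyl]ethenyl}-2,3-dihydro-1-benzofuran-4-ol, via 5-phenylselanyl ketone 17 (not isolated), via cross-conjugated dienone 18 (not isolated)
Conditions: LiN(iPr)2, THF, −78 °C; PhSeBr, −78 °C; then H2O2, pyridine, CH2Cl2, 0 → 23 °C
Reagents that add atoms: none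
Why: Kinetic α′-deprotonation of the vinylogous ester at C5 and selenenylation give 17; oxidation at selenium and selenoxide syn-elimination toward the only β-hydrogen (C6–H) give dienone 18, which tautomerises to the phenol, the standard cyclohexenone-to-phenol dehydrogenation. Unsaturation cannot enter C2–C3 because C3 is not enolisable and the leaving group sits on C5, so both stereocentres are untouched and both C6 epimers converge.

Step 10
Reactants: 19 (2R,3R)-2-[4-(benzyloxy)-3-methoxyphenyl]-3-[3,5-bis(benzyloxy)phenyl]-6-{(E)-2-[4-(benzyloxy)-3-methoxyphenyl]ethenyl}-2,3-dihydro-1-benzofuran-4-ol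
Product: 20 5-[(2R,3R)-4-hydroxy-2-(4-hydroxy-3-methoxyphenyl)-6-[(E)-2-(4-hydroxy-3-methoxyphenyl)ethenyl]-2,3-dihydro-1-benzofuran-3-yl]benzene-1,3-diol
Conditions: BCl3, C6HMe5, CH2Cl2, −78 °C
Reagents that add atoms: none
Why: Lewis-acid cleavage of aryl benzyl ethers with pentamethylbenzene as benzyl-cation scavenger, which at −78 °C spares aryl methyl ethers and the stilbene and prevents re-benzylation of the electron-rich rings. C3 is not touched, and any reversible opening of C2–O1 would re-close trans to it.

## Compound list

1 | (2S,5S)-hexane-2,5-diol | C[C@H](O)CC[C@H](C)O | starting material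
2 | (2S,5S)-hexane-2,5-diyl dimethanesulfonate | C[C@H](OS(C)(=O)=O)CC[C@H](C)OS(C)(=O)=O | intermediate
3 | (2R,5R)-2,5-dimethylthiolane | C[C@@H]1CC[C@@H](C)S1 | intermediate
4 | [4-(benzyloxy)-3-methoxyphenyl]methanol | OCc1ccc(OCc2ccccc2)c(OC)c1 | starting material
5 | 1-(benzyloxy)-4-(bromomethyl)-2-methoxybenzene | BrCc1ccc(OCc2ccccc2)c(OC)c1 | intermediate
6 | (2R,5R)-1-[4-(benzyloxy)-3-methoxybenzyl]-2,5-dimethylthiolan-1-ium tetrafluoroborate | C[C@@H]1CC[C@@H](C)[S+]1Cc1ccc(OCc2ccccc2)c(OC)c1.F[B-](F)(F)F | intermediate
7 | 4-(benzyloxy)-3-methoxybenzaldehyde | O=Cc1ccc(OCc2ccccc2)c(OC)c1 | starting material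
8 | (2E)-3-[4-(benzyloxy)-3-methoxyphenyl]prop-2-enal | O=C/C=C/c1ccc(OCc2ccccc2)c(OC)c1 | intermediate
9 | (3E,5E)-6-[4-(benzyloxy)-3-methoxyphenyl]hexa-3,5-dien-2-one | CC(=O)/C=C/C=C/c1ccc(OCc2ccccc2)c(OC)c1 | intermediate
10 | ethyl 6-{(E)-2-[4-(benzyloxy)-3-methoxyphenyl]ethenyl}-2,4-dioxocyclohexane-1-carboxylate (sodium enolate in the flask, relative configuration unassigned) | CCOC(=O)C1C(=O)CC(=O)CC1/C=C/c1ccc(OCc2ccccc2)c(OC)c1 | intermediate (not isolated)
11 | 5-{(E)-2-[4-(benzyloxy)-3-methoxyphenyl]ethenyl}cyclohexane-1,3-dione | O=C1CC(=O)CC(/C=C/c2ccc(OCc3ccccc3)c(OC)c2)C1 | intermediate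
12 | 3,5-bis(benzyloxy)benzaldehyde | O=Cc1cc(OCc2ccccc2)cc(OCc2ccccc2)c1 | starting material
13 | 2-[3,5-bis(benzyloxy)benzylidene]-5-{(E)-2-[4-(benzyloxy)-3-methoxyphenyl]ethenyl}cyclohexane-1,3-dione (racemic) | O=C1CC(/C=C/c2ccc(OCc3ccccc3)c(OC)c2)CC(=O)C1=Cc1cc(OCc2ccccc2)cc(OCc2ccccc2)c1 | intermediate (not isolated)
14 | 2,2'-{[3,5-bis(benzyloxy)phenyl]methanediyl}bis(5-{(E)-2-[4-(benzyloxy)-3-methoxyphenyl]ethenyl}cyclohexane-1,3-dione) (stereoisomer mixture, drawn as the tetraketone) | O=C1CC(/C=C/c2ccc(OCc3ccccc3)c(OC)c2)CC(=O)C1C(c1cc(OCc2ccccc2)cc(OCc2ccccc2)c1)C1C(=O)CC(/C=C/c2ccc(OCc3ccccc3)c(OC)c2)CC1=O | intermediate (not isolated)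
15 | 2-{(1R,2S)-2-[4-(benzyloxy)-3-methoxyphenyl]-1-[3,5-bis(benzyloxy)phenyl]-2-[(2R,5R)-2,5-dimethylthiolan-1-ium-1-yl]ethyl}-5-{(E)-2-[4-(benzyloxy)-3-methoxyphenyl]ethenyl}-3-oxocyclohex-1-en-1-olate (both ring epimers) | C[C@@H]1CC[C@@H](C)[S+]1[C@H](c1ccc(OCc2ccccc2)c(OC)c1)[C@@H](C1=C([O-])CC(/C=C/c2ccc(OCc3ccccc3)c(OC)c2)CC1=O)c1cc(OCc2ccccc2)cc(OCc2ccccc2)c1 | intermediate (not isolated)
16 | (2R,3R)-2-[4-(benzyloxy)-3-methoxyphenyl]-3-[3,5-bis(benzyloxy)phenyl]-6-{(E)-2-[4-(benzyloxy)-3-methoxyphenyl]ethenyl}-3,5,6,7-tetrahydro-1-benzofuran-4(2H)-one (both C6 epimers) | COc1cc(/C=C/C2CC(=O)C3=C(C2)O[C@@H](c2ccc(OCc4ccccc4)c(OC)c2)[C@@H]3c2cc(OCc4ccccc4)cc(OCc4ccccc4)c2)ccc1OCc1ccccc1 | intermediate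
17 | (2R,3R)-2-[4-(benzyloxy)-3-methoxyphenyl]-3-[3,5-bis(benzyloxy)phenyl]-6-{(E)-2-[4-(benzyloxy)-3-methoxyphenyl]ethenyl}-5-(phenylselanyl)-3,5,6,7-tetrahydro-1-benzofuran-4(2H)-one (C5 and C6 unassigned) | COc1cc(/C=C/C2C([Se]c4ccccc4)C(=O)C3=C(C2)O[C@@H](c2ccc(OCc4ccccc4)c(OC)c2)[C@@H]3c2cc(OCc4ccccc4)cc(OCc4ccccc4)c2)ccc1OCc1ccccc1 | intermediate (not isolated)
18 | (2R,3R)-2-[4-(benzyloxy)-3-methoxyphenyl]-3-[3,5-bis(benzyloxy)phenyl]-6-{(E)-2-[4-(benzyloxy)-3-methoxyphenyl]ethenyl}-2,3-dihydro-1-benzofuran-4(7H)-one | COc1cc(/C=C/C2=CC(=O)C3=C(C2)O[C@@H](c2ccc(OCc4ccccc4)c(OC)c2)[C@@H]3c2cc(OCc4ccccc4)cc(OCc4ccccc4)c2)ccc1OCc1ccccc1 | intermediate (not isolated)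
19 | (2R,3R)-2-[4-(benzyloxy)-3-methoxyphenyl]-3-[3,5-bis(benzyloxy)phenyl]-6-{(E)-2-[4-(benzyloxy)-3-methoxyphenyl]ethenyl}-2,3-dihydro-1-benzofuran-4-ol | COc1cc(/C=C/c2cc(O)c3c(c2)O[C@@H](c2ccc(OCc4ccccc4)c(OC)c2)[C@@H]3c2cc(OCc4ccccc4)cc(OCc4ccccc4)c2)ccc1OCc1ccccc1 | intermediate
20 | 5-[(2R,3R)-4-hydroxy-2-(4-hydroxy-3-methoxyphenyl)-6-[(E)-2-(4-hydroxy-3-methoxyphenyl)ethenyl]-2,3-dihydro-1-benzofuran-3-yl]benzene-1,3-diol | COc1cc(/C=C/c2cc(O)c3c(c2)O[C@@H](c2ccc(O)c(OC)c2)[C@@H]3c2cc(O)cc(O)c2)ccc1O | target

## Step count and least certain steps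

Total step count: 10. Longest linear sequence: 6 steps (7 → 8 → 9 → 11 → 16 → 19 → 20; the branch 1 → 2 → 3 → 6 → 16 → 19 → 20 is equally long).

**Step 8 (key step).** The most likely failure is insufficient enantiofacial discrimination: this thiolane class is established for benzylidene transfer to aldehydes, and here proton exchange at the sulfonium-bearing carbon of 15 before closure could erode the sense at C2. A second failure mode is leakage of ylide into epoxidation of residual 12 while 13 is only slowly released from 14. The fallback moves enantiocontrol from the ylide to a resolution. It sets out from 5, 11 and 12: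
- S-alkylation of tetrahydrothiophene with 5 (NaBF4, acetone) gives 1-[4-(benzyloxy)-3-methoxybenzyl]thiolan-1-ium tetrafluoroborate F1.
- The same cascade with 11 and 12 through 13 and 14 gives the racemic trans ketone rac-16 F2; its trans selectivity does not depend on the sulfide.
- Dehydrogenation under the conditions of step 9 gives the racemic phenol rac-19 F3.
- Preparative chromatography on a chiral stationary phase resolves F3; the (2R,3R) enantiomer is 19, where the route is rejoined.

**Step 9.** What may go wrong is attack of electrophilic selenium on the stilbene or the electron-rich rings, selenenylation cis to the styryl group so that the selenoxide lacks a syn β-hydrogen, and oxidation of the newly formed electron-rich phenol by peroxide and selenium by-products. The fallback is a Saegusa–Ito dehydrogenation setting out from 16: LiN(iPr)2 and Me3SiCl (THF, −78 °C) give the silyl dienol ether (2R,3R)-2-[4-(benzyloxy)-3-methoxyphenyl]-3-[3,5-bis(benzyloxy)phenyl]-6-{(E)-2-[4-(benzyloxy)-3-methoxyphenyl]ethenyl}-4-[(trimethylsilyl)oxy]-2,3,6,7-tetrahydro-1-benzofuran F4. Pd(OAc)2 in MeCN at 23 °C converts F4 into dienone 18, which tautomerises to 19, where the route is rejoined. No electrophilic selenium or peroxide is used, and the site of dehydrogenation is fixed by the silyl enol ether.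

**Step 7.** What may go wrong is ethoxide-induced oligomerisation and retro-aldol cleavage of dienone 9 before the Claisen closure, with 1,6-addition draining material, and losses in the hot acidic decarboxylation. The fallback changes the disconnection of the dione ring and sets out from 8: Wittig olefination with Ph3P=CHCO2Et gives ethyl (2E,4E)-5-[4-(benzyloxy)-3-methoxyphenyl]penta-2,4-dienoate F5. A consecutive Michael–Claisen reaction of the acetone enolate with F5 (KOtBu, acetone, THF) gives 11 directly, without a decarboxylation, and the route is rejoined at 11.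

**Step 4.** What may go wrong is slow and reversible alkylation of the hindered sulfide and ionisation of the 4-alkoxybenzyl sulfonium salt during isolation, with loss of the sulfide. The fallback bypasses the bromide and sets out from 4 and 3: HBF4·OEt2 in Et2O at 0 °C ionises the benzylic alcohol and the sulfide captures the cation, giving 6 directly, where the route is rejoined. This detour makes no new compound (entry F0).

The final debenzylation is rated below these, since BCl3 with a cation scavenger at −78 °C is routine for aryl benzyl ethers beside stilbenes and aryl methyl ethers.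

## Further compounds

F1 | step 8 | 1-[4-(benzyloxy)-3-methoxybenzyl]thiolan-1-ium tetrafluoroborate | COc1cc(C[S+]2CCCC2)ccc1OCc1ccccc1.F[B-](F)(F)F
F2 | step 8 | rac-16, racemic trans-2-[4-(benzyloxy)-3-methoxyphenyl]-3-[3,5-bis(benzyloxy)phenyl]-6-{(E)-2-[4-(benzyloxy)-3-methoxyphenyl]ethenyl}-3,5,6,7-tetrahydro-1-benzofuran-4(2H)-one (both enantiomers, C6 epimers) | COc1cc(/C=C/C2CC(=O)C3=C(C2)O[C@@H](c2ccc(OCc4ccccc4)c(OC)c2)[C@@H]3c2cc(OCc4ccccc4)cc(OCc4ccccc4)c2)ccc1OCc1ccccc1.COc1cc(/C=C/C2CC(=O)C3=C(C2)O[C@H](c2ccc(OCc4ccccc4)c(OC)c2)[C@H]3c2cc(OCc4ccccc4)cc(OCc4ccccc4)c2)ccc1OCc1ccccc1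
F3 | step 8 | rac-19, racemic trans-2-[4-(benzyloxy)-3-methoxyphenyl]-3-[3,5-bis(benzyloxy)phenyl]-6-{(E)-2-[4-(benzyloxy)-3-methoxyphenyl]ethenyl}-2,3-dihydro-1-benzofuran-4-ol (both enantiomers) | COc1cc(/C=C/c2cc(O)c3c(c2)O[C@@H](c2ccc(OCc4ccccc4)c(OC)c2)[C@@H]3c2cc(OCc4ccccc4)cc(OCc4ccccc4)c2)ccc1OCc1ccccc1.COc1cc(/C=C/c2cc(O)c3c(c2)O[C@H](c2ccc(OCc4ccccc4)c(OC)c2)[C@H]3c2cc(OCc4ccccc4)cc(OCc4ccccc4)c2)ccc1OCc1ccccc1
F4 | step 9 | (2R,3R)-2-[4-(benzyloxy)-3-methoxyphenyl]-3-[3,5-bis(benzyloxy)phenyl]-6-{(E)-2-[4-(benzyloxy)-3-methoxyphenyl]ethenyl}-4-[(trimethylsilyl)oxy]-2,3,6,7-tetrahydro-1-benzofuran (C6 epimers) | COc1cc(/C=C/C2C=C(O[Si](C)(C)C)C3=C(C2)O[C@@H](c2ccc(OCc4ccccc4)c(OC)c2)[C@@H]3c2cc(OCc4ccccc4)cc(OCc4ccccc4)c2)ccc1OCc1ccccc1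
F5 | step 7 | ethyl (2E,4E)-5-[4-(benzyloxy)-3-methoxyphenyl]penta-2,4-dienoate | CCOC(=O)/C=C/C=C/c1ccc(OCc2ccccc2)c(OC)c1
F0 | step 4 | none | none
A1 | alternative 1 | 2-{1-[3,5-bis(benzyloxy)phenyl]-2-[4-(benzyloxy)-3-methoxyphenyl]-2-(tert-butyldimethylsilyloxy)ethyl}-5-{(E)-2-[4-(benzyloxy)-3-methoxyphenyl]ethenyl}-3-(triisopropylsilyloxy)phenol, stereocentres as in the target | Oc1cc(/C=C/c2ccc(OCc3ccccc3)c(OC)c2)cc(O[Si](C(C)C)(C(C)C)C(C)C)c1[C@@H](c1cc(OCc2ccccc2)cc(OCc2ccccc2)c1)[C@@H](O[Si](C)(C)C(C)(C)C)c1ccc(OCc2ccccc2)c(OC)c1
A2 | alternative 1 | 3-{(E)-2-[4-(benzyloxy)-3-methoxyphenyl]ethenyl}cyclobut-2-en-1-one | O=C1CC(/C=C/c2ccc(OCc3ccccc3)c(OC)c2)=C1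
A3 | alternative 1 | {[3-[3,5-bis(benzyloxy)phenyl]-4-[4-(benzyloxy)-3-methoxyphenyl]-4-(tert-butyldimethylsilyloxy)but-1-yn-1-yl]oxy}triisopropylsilane, stereocentres as in A1 | CC(C)[Si](OC#C[C@@H](c1cc(OCc2ccccc2)cc(OCc2ccccc2)c1)[C@@H](O[Si](C)(C)C(C)(C)C)c1ccc(OCc2ccccc2)c(OC)c1)(C(C)C)C(C)C
A4 | alternative 2 | racemic 4-(benzyloxy)-6-bromo-2-[4-(benzyloxy)-3-methoxyphenyl]-1-benzofuran-3(2H)-one | O=C1C(c2ccc(OCc3ccccc3)c(OC)c2)Oc2cc(Br)cc(OCc3ccccc3)c12
A5 | alternative 2 | 3-(benzyloxy)-5-bromo-2-(trimethylsilyl)phenyl trifluoromethanesulfonate | C[Si](C)(C)c1c(OCc2ccccc2)cc(Br)cc1OS(=O)(=O)C(F)(F)F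
A6 | alternative 2 | racemic methyl 2-[4-(benzyloxy)-3-methoxyphenyl]-2-hydroxyacetate | COC(=O)C(O)c1ccc(OCc2ccccc2)c(OC)c1
A7 | alternative 3 | (2R,3R)-3-[3,5-bis(benzyloxy)phenyl]-6-{(E)-2-[4-(benzyloxy)-3-methoxyphenyl]ethenyl}-2-(4-hydroxy-3-methoxyphenyl)-2,3-dihydro-1-benzofuran-4-ol | COc1cc(/C=C/c2cc(O)c3c(c2)O[C@@H](c2ccc(O)c(OC)c2)[C@@H]3c2cc(OCc4ccccc4)cc(OCc4ccccc4)c2)ccc1OCc1ccccc1
A8 | alternative 3 | 2-{1-[3,5-bis(benzyloxy)phenyl]-2-(4-hydroxy-3-methoxyphenyl)ethyl}-5-{(E)-2-[4-(benzyloxy)-3-methoxyphenyl]ethenyl}benzene-1,3-diol, stereocentre as C3 of the target | COc1cc(/C=C/c2cc(O)c(c(O)c2)[C@H](Cc2ccc(O)c(OC)c2)c2cc(OCc3ccccc3)cc(OCc3ccccc3)c2)ccc1OCc1ccccc1
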